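**Plan**

- Retrosynthesis: the TIPS ether on the B-ring phenol is removed last; ring A is taken back to a non-aromatic dihydrophloroglucinol (C7 carbinol); ring C is then cut at C2–C3 and O1–C8a, which gives a chroman aldehyde and a 1-methoxy-3-silyloxy diene built on a 2-acetyl-3-methoxycyclohexenone.
- Enabling feature: O1–C8a=C4a–C4=O is a vinylogous ester and ring A is the tris-enol of a cyclohexane-1,3,5-trione. C8a can therefore carry OMe as a leaving group, C3=C4(OSi)–C4a=C8a(OMe) is a hetero-Diels–Alder diene, and one alcohol oxidation at C7 afterwards restores aromatic ring A.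
- Diene (from phloroglucinol): carbonyl reduction, enol ether, α-iodination, α′-prenylation, Stille acetylation, enol silane. The prenyl group is placed next to the carbonyl that becomes C5, which fixes 6- over 8-prenylation.
- Aldehyde (from 5-bromo-2,3-dihydroxybenzaldehyde): side chain by B-alkyl Suzuki coupling, chroman ring by epoxide opening, dienyl chain by Horner–Wadsworth–Emmons olefination, formyl group from the bromide.
- Ring order: chroman ring first, then ring C on the preformed carbocycle A, then aromatisation of A, then desilylation.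
- Stereochemistry: the quaternary chroman carbon comes from a Katsuki–Sharpless epoxidation followed by invertive 6-exo epoxide opening; flavanone C2 comes from the chiral titanium–BINOL catalyst in the key step.

Key step: step 18

Remark: 3, 4, 7, 9–12 and 31–33 are racemic or diastereomeric at ring-A carbons that become sp2 in step 19, and 19–23 are epimeric at the acetal carbon. Compound 17 is assumed to be a catalogue compound.

**Route**

Step 1
Reactants: 1 phloroglucinol
Product: 2 5-hydroxycyclohexane-1,3-dione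
Conditions: NaBH4, aq. NaOH, 0 °C → rt; then HCl to pH 3
Reagents that add atoms: none
Why: In aqueous base phloroglucinol reacts as its cyclohexanetrione tautomer, so hydride reduces one carbonyl and the reaction should stop at the stabilised 1,3-dione enolate (carbonyl reduction of a keto tautomer).

Step 2
Reactants: 2 5-hydroxycyclohexane-1,3-dione
Product: 3 5-hydroxy-3-methoxycyclohex-2-en-1-one
Conditions: Me3SiCHN2, toluene/MeOH, 0 °C → rt
Reagents that add atoms: (trimethylsilyl)diazomethane C[Si](C)(C)C=[N+]=[N-]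
Why: O-methylation of the acidic enol of a symmetric cyclic 1,3-dione by diazoalkane methyl transfer should give the single possible vinylogous ester without acid or base that could dehydrate the β-hydroxy ketone.

Step 3
Reactants: 3 5-hydroxy-3-methoxycyclohex-2-en-1-one
Product: 4 5-hydroxy-2-iodo-3-methoxycyclohex-2-en-1-one
Conditions: I2, pyridine, CH2Cl2, 0 °C → rt
Reagents that add atoms: iodine II
Why: Electrophilic α-iodination of a β-alkoxy enone at its nucleophilic α-carbon, placed before the prenylation so that no iodoetherification of a prenyl alkene by the neighbouring hydroxyl can compete.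

Step 4
Reactants: 4 5-hydroxy-2-iodo-3-methoxycyclohex-2-en-1-one; 5 1-bromo-3-methylbut-2-ene
Product: 7 5-hydroxy-2-iodo-3-methoxy-6-(3-methylbut-2-enyl)cyclohex-2-en-1-one, via dilithium dianion 6 (not isolated)
Conditions: LiN(iPr)2 (2.2 equiv), THF, −78 °C; 5, DMPU, −78 → −30 °C; H2O
Reagents that add atoms: none
Why: Stork–Danheiser kinetic α′-deprotonation of the vinylogous ester combined with a Fráter–Seebach-type dianion alkylation, in which the lithium alkoxide is too poor a leaving group for β-elimination and should direct the prenyl group trans (relative configuration is irrelevant, both centres become sp2 later); this step fixes the prenyl group next to the carbonyl that becomes C5.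

Step 5
Reactants: 7 5-hydroxy-2-iodo-3-methoxy-6-(3-methylbut-2-enyl)cyclohex-2-en-1-one; 8 tributyl(1-ethoxyvinyl)stannane
Product: 10 2-acetyl-5-hydroxy-3-methoxy-6-(3-methylbut-2-enyl)cyclohex-2-en-1-one, via ethoxyvinyl enol ether 9 (not isolated)
Conditions: Pd(PPh3)4 (5 mol%), CuI (10 mol%), DMF, 60 °C; then aq. oxalic acid, THF, 0 °C
Reagents that add atoms: water O
Why: Stille coupling of an α-iodoenone with an acetyl anion equivalent, followed by mild hydrolysis in which the simple enol ether should protonate at carbon far faster than the push–pull vinylogous ester.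

Step 6
Reactants: 10 2-acetyl-5-hydroxy-3-methoxy-6-(3-methylbut-2-enyl)cyclohex-2-en-1-one
Product: 12 3-methoxy-6-(3-methylbut-2-enyl)-5-(triethylsilyloxy)-2-[1-(triethylsilyloxy)vinyl]cyclohex-2-en-1-one, via dilithium enolate 11 (not isolated)
Conditions: LiN(iPr)2 (2.2 equiv), THF, −78 °C; Et3SiCl (2.5 equiv), −78 → 0 °C; pentane, filtration
Reagents that add atoms: chlorotriethylsilane CC[Si](Cl)(CC)CC
Why: Kinetic enolisation at the unhindered acetyl methyl group (γ-deprotonation of vinylogous esters and abstraction of the tertiary α′-hydrogen are slower) and O-silylation of both oxyanions should give the 1-methoxy-3-silyloxy diene with its carbinol protected.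

Step 7
Reactants: 13 but-2-yn-1-ol
Product: 15 (2Z)-3-iodobut-2-en-1-ol, via sodium alkenylaluminate 14 (not isolated)
Conditions: NaAlH2(OCH2CH2OMe)2, THF, 0 °C → rt; I2, THF, −78 → 0 °C; aq. potassium sodium tartrate
Reagents that add atoms: iodine II
Why: Hydroxyl-directed trans-hydroalumination of a propargylic alcohol through a five-membered oxaaluminacycle places aluminium at C3 cis to the CH2O group, and iodinolysis with retention should give the Z-iodide.

Step 8
Reactants: 5 1-bromo-3-methylbut-2-ene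
Product: 16 diethyl (3-methylbut-2-enyl)phosphonate
Conditions: P(OEt)3, neat, 120 °C
Reagents that add atoms: triethyl phosphite CCOP(OCC)OCC
Why: Michaelis–Arbuzov reaction of a primary allylic bromide.

Step 9
Reactants: 17 5-bromo-2,3-dihydroxybenzaldehyde
Product: 18 5-bromo-2-hydroxy-3-(triisopropylsilyloxy)benzaldehyde
Conditions: iPr3SiCl (1.05 equiv), imidazole, DMF, 0 °C → rt
Reagents that add atoms: chlorotriisopropylsilane CC(C)[Si](Cl)(C(C)C)C(C)C
Why: Selective silylation of the 3-hydroxyl, because the 2-hydroxyl is held in a hydrogen bond to the formyl group and any silyl migration is also driven to O3, which frees the more acidic ortho-formyl phenol.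

Step 10
Reactants: 18 5-bromo-2-hydroxy-3-(triisopropylsilyloxy)benzaldehyde
Product: 19 5-bromo-2-(tetrahydro-2H-pyran-2-yloxy)-3-(triisopropylsilyloxy)benzaldehyde
Conditions: 3,4-dihydro-2H-pyran, PPTS (cat.), CH2Cl2, rt
Reagents that add atoms: 3,4-dihydro-2H-pyran C1CCOC=C1
Why: Acid-catalysed acetalisation of the phenol under base-free conditions, so that the silyl group cannot migrate between the catechol oxygens in the later basic steps and acid alone can unmask the phenol in step 14.

Step 11
Reactants: 19 5-bromo-2-(tetrahydro-2H-pyran-2-yloxy)-3-(triisopropylsilyloxy)benzaldehyde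
Product: 20 2-[4-bromo-2-ethenyl-6-(triisopropylsilyloxy)phenoxy]tetrahydro-2H-pyran
Conditions: Ph3PCH3Br, NaN(SiMe3)2, THF, 0 °C → rt
Reagents that add atoms: methyltriphenylphosphonium bromide C[P+](c1ccccc1)(c1ccccc1)c1ccccc1.[Br-]
Why: Wittig methylenation of an aromatic aldehyde with a preformed ylide, to which the aryl bromide, acetal and silyl ether are inert.

Step 12
Reactants: 20 2-[4-bromo-2-ethenyl-6-(triisopropylsilyloxy)phenoxy]tetrahydro-2H-pyran; 15 (2Z)-3-iodobut-2-en-1-ol
Product: 22 (2Z)-5-[5-bromo-2-(tetrahydro-2H-pyran-2-yloxy)-3-(triisopropylsilyloxy)phenyl]-3-methylpent-2-en-1-ol, via alkylborane 21 (not isolated)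
Conditions: 9-BBN-H, THF, 0 °C → rt; then 15, Pd(dppf)Cl2 (5 mol%), AsPh3, aq. K3PO4, DMF, rt
Reagents that add atoms: none
Why: Anti-Markovnikov hydroboration of the styrene and B-alkyl Suzuki–Miyaura coupling, in which the alkenyl iodide should react far faster than the electron-rich aryl bromide and the Z geometry of 15 is retained.

Step 13
Reactants: 22 (2Z)-5-[5-bromo-2-(tetrahydro-2H-pyran-2-yloxy)-3-(triisopropylsilyloxy)phenyl]-3-methylpent-2-en-1-ol
Product: 23 [(2S,3R)-3-{2-[5-bromo-2-(tetrahydro-2H-pyran-2-yloxy)-3-(triisopropylsilyloxy)phenyl]ethyl}-3-methyloxiran-2-yl]methanol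
Conditions: Ti(OiPr)4 (10 mol%), L-(+)-diisopropyl tartrate (12 mol%), tBuOOH, 4 Å MS, CH2Cl2, −20 °C
Reagents that add atoms: tert-butyl hydroperoxide CC(C)(C)OO
Why: Katsuki–Sharpless asymmetric epoxidation, in which the L-(+)-tartrate catalyst should deliver oxygen to the same face as it does for nerol-type Z-3,3-disubstituted allylic alcohols and so set the (2S,3R) epoxide.

Step 14
Reactants: 23 [(2S,3R)-3-{2-[5-bromo-2-(tetrahydro-2H-pyran-2-yloxy)-3-(triisopropylsilyloxy)phenyl]ethyl}-3-methyloxiran-2-yl]methanol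
Product: 25 (1S)-1-[(2S)-6-bromo-2-methyl-8-(triisopropylsilyloxy)-3,4-dihydro-2H-chromen-2-yl]ethane-1,2-diol, via free phenol 24 (not isolated)
Conditions: CSA (10 mol%), MeOH (5 equiv), CH2Cl2, 0 °C → rt
Reagents that add atoms: none
Why: Acid releases the phenol, which should open the activated epoxide at its tertiary carbon in a 6-exo-tet mode with inversion (acid-catalysed intramolecular epoxide opening), turning the (3R) epoxide carbon into the (2S) quaternary chroman carbon while the carbinol keeps its configuration.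

Step 15
Reactants: 25 (1S)-1-[(2S)-6-bromo-2-methyl-8-(triisopropylsilyloxy)-3,4-dihydro-2H-chromen-2-yl]ethane-1,2-diol
Product: 26 (2S)-6-bromo-2-methyl-8-(triisopropylsilyloxy)-3,4-dihydro-2H-chromene-2-carbaldehyde
Conditions: NaIO4, THF/pH 7 buffer, 0 °C
Reagents that add atoms: none
Why: Periodate glycol cleavage; the α-carbon of the aldehyde is quaternary and cannot epimerise.

Step 16
Reactants: 26 (2S)-6-bromo-2-methyl-8-(triisopropylsilyloxy)-3,4-dihydro-2H-chromene-2-carbaldehyde; 16 diethyl (3-methylbut-2-enyl)phosphonate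
Product: 28 (2S)-6-bromo-2-methyl-2-[(1E)-4-methylpenta-1,3-dienyl]-8-(triisopropylsilyloxy)-3,4-dihydro-2H-chromene, via lithiated phosphonate 27 (not isolated)
Conditions: 16, n-BuLi, THF, −78 °C; then 26, DMPU, −78 °C → rt
Reagents that add atoms: none
Why: Horner–Wadsworth–Emmons olefination with an allylic phosphonate, which should attack through its unhindered α-carbon and give the E-disubstituted alkene of the diene.

Step 17
Reactants: 28 (2S)-6-bromo-2-methyl-2-[(1E)-4-methylpenta-1,3-dienyl]-8-(triisopropylsilyloxy)-3,4-dihydro-2H-chromene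
Product: 30 (2S)-2-methyl-2-[(1E)-4-methylpenta-1,3-dienyl]-8-(triisopropylsilyloxy)-3,4-dihydro-2H-chromene-6-carbaldehyde, via aryllithium 29 (not isolated)
Conditions: n-BuLi, THF, −78 °C; DMF, −78 → 0 °C; H2O
Reagents that add atoms: N,N-dimethylformamide CN(C)C=O
Why: Bromine–lithium exchange and formylation with DMF; the lithium sits meta to the silyloxy group, so no silyl migration to carbon is possible, and the diene is inert at −78 °C.

Step 18
Reactants: 30 (2S)-2-methyl-2-[(1E)-4-methylpenta-1,3-dienyl]-8-(triisopropylsilyloxy)-3,4-dihydro-2H-chromene-6-carbaldehyde; 12 3-methoxy-6-(3-methylbut-2-enyl)-5-(triethylsilyloxy)-2-[1-(triethylsilyloxy)vinyl]cyclohex-2-en-1-one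
Product: 32 (2S)-7-hydroxy-6-(3-methylbut-2-enyl)-2-[(2S)-2-methyl-2-[(1E)-4-methylpenta-1,3-dienyl]-8-(triisopropylsilyloxy)-3,4-dihydro-2H-chromen-6-yl]-2,3,7,8-tetrahydro-4H-chromene-4,5(6H)-dione, via silyl aldol adduct 31 (not isolated)
Conditions: Ti(OiPr)4 (10 mol%), (S)-BINOL (20 mol%), 4 Å MS, Et2O, −20 °C → rt; then PPTS, CH2Cl2/MeOH, 0 °C → rt
Reagents that add atoms: none
Why: The chiral titanium BINOLate activates aldehyde 30, and the exocyclic enol silane terminus of 12 (future C3) adds to the formyl carbon (future C2) in a Mukaiyama aldol step to give 31; PPTS in methanol then removes the silyl groups and the C2 oxygen adds to C8a of the doubly activated β-methoxy enedione and expels methanol, so the C2–C3 and O1–C8a bonds of ring C arise in one operation as a formal [4+2] cycloaddition. The closest known reaction type is the hetero-Diels–Alder reaction of aldehydes with 1-alkoxy-3-silyloxy-1,3-dienes catalysed by BINOL complexes of tetravalent titanium, which runs through the same aldol-then-cyclise pathway. Ring C closes by a 6-endo-trig conjugate addition followed by β-elimination at the vinylogous ester carbon; the aldol step itself closes no ring. The new stereocentre C2 is under catalyst control: by analogy with allylations and aldol additions to aromatic aldehydes with the same (S)-BINOL complex, attack should occur on the Si face and give (2S) (the antipodal ligand would be used if the first run showed the opposite sense), while the racemic C6/C7 centres of 12 are remote from the reacting carbon and are erased in step 19. The step needs regioselective ring closure, secured because only the methoxy-bearing carbon carries a leaving group, so the carbonyl next to the prenyl carbon becomes C5 and the 6-prenyl, not the 8-prenyl, skeleton results; it also needs mild acid (PPTS, not a strong acid) so that the para-alkoxybenzylic C2–O bond and the dienyl ether of the chroman are not ionised.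

Step 19
Reactants: 32 (2S)-7-hydroxy-6-(3-methylbut-2-enyl)-2-[(2S)-2-methyl-2-[(1E)-4-methylpenta-1,3-dienyl]-8-(triisopropylsilyloxy)-3,4-dihydro-2H-chromen-6-yl]-2,3,7,8-tetrahydro-4H-chromene-4,5(6H)-dione
Product: 34 (2S)-5,7-dihydroxy-6-(3-methylbut-2-enyl)-2-[(2S)-2-methyl-2-[(1E)-4-methylpenta-1,3-dienyl]-8-(triisopropylsilyloxy)-3,4-dihydro-2H-chromen-6-yl]-2,3-dihydro-4H-chromen-4-one, via cyclohexanetrione 33 (not isolated)
Conditions: DMP (1,1,1-triacetoxy-1,1-dihydro-1,2-benziodoxol-3(1H)-one, 1.1 equiv), NaHCO3, CH2Cl2, 0 °C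
Reagents that add atoms: none
Why: Periodinane oxidation of the β-hydroxy ketone gives a 1,3,5-trioxygenated ring that should tautomerise at once to the aromatic phloroglucinol ring A; this removes the C6/C7 stereocentres, leaves C2 untouched, and limiting the oxidant at 0 °C should spare the new phenol.

Step 20
Reactants: 34 (2S)-5,7-dihydroxy-6-(3-methylbut-2-enyl)-2-[(2S)-2-methyl-2-[(1E)-4-methylpenta-1,3-dienyl]-8-(triisopropylsilyloxy)-3,4-dihydro-2H-chromen-6-yl]-2,3-dihydro-4H-chromen-4-one
Product: 35 (2S)-5,7-dihydroxy-2-[(2S)-8-hydroxy-2-methyl-2-[(1E)-4-methylpenta-1,3-dienyl]-3,4-dihydro-2H-chromen-6-yl]-6-(3-methylbut-2-enyl)-2,3-dihydro-4H-chromen-4-one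
Conditions: Bu4NF (1.2 equiv), AcOH (1.5 equiv), THF, 0 °C
Reagents that add atoms: none
Why: Fluoride cleavage of the aryl silyl ether, buffered with acetic acid so that the flavanone does not equilibrate with its chalcone (which would racemise C2) and no acid strong enough to ionise the dienyl ether or cyclise the prenyl phenol is present.

**Compound list**

1 | phloroglucinol (benzene-1,3,5-triol) | Oc1cc(O)cc(O)c1 | starting material
2 | 5-hydroxycyclohexane-1,3-dione | O=C1CC(O)CC(=O)C1 | intermediate
3 | 5-hydroxy-3-methoxycyclohex-2-en-1-one (racemic) | COC1=CC(=O)CC(O)C1 | intermediate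
4 | 5-hydroxy-2-iodo-3-methoxycyclohex-2-en-1-one (racemic) | COC1=C(I)C(=O)CC(O)C1 | intermediate
5 | 1-bromo-3-methylbut-2-ene (prenyl bromide) | CC(C)=CCBr | starting material
6 | dilithium alkoxide enolate (dianion) of 4 | [Li+].[Li+].COC1=C(I)C([O-])=CC([O-])C1 | intermediate
7 | 5-hydroxy-2-iodo-3-methoxy-6-(3-methylbut-2-enyl)cyclohex-2-en-1-one (racemic; trans expected) | COC1=C(I)C(=O)C(CC=C(C)C)C(O)C1 | intermediate
8 | tributyl(1-ethoxyvinyl)stannane | CCCC[Sn](CCCC)(CCCC)C(=C)OCC | starting material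
9 | 2-(1-ethoxyvinyl)-5-hydroxy-3-methoxy-6-(3-methylbut-2-enyl)cyclohex-2-en-1-one (racemic) | CCOC(=C)C1=C(OC)CC(O)C(CC=C(C)C)C1=O | intermediate
10 | 2-acetyl-5-hydroxy-3-methoxy-6-(3-methylbut-2-enyl)cyclohex-2-en-1-one (racemic) | CC(=O)C1=C(OC)CC(O)C(CC=C(C)C)C1=O | intermediate
11 | dilithium alkoxide enolate of 10 | [Li+].[Li+].C=C([O-])C1=C(OC)CC([O-])C(CC=C(C)C)C1=O | intermediate
12 | 3-methoxy-6-(3-methylbut-2-enyl)-5-(triethylsilyloxy)-2-[1-(triethylsilyloxy)vinyl]cyclohex-2-en-1-one (racemic) | C=C(O[Si](CC)(CC)CC)C1=C(OC)CC(O[Si](CC)(CC)CC)C(CC=C(C)C)C1=O | intermediate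
13 | but-2-yn-1-ol | CC#CCO | starting material
14 | sodium 2,2-bis(2-methoxyethoxy)-3-methyl-2,5-dihydro-1,2-oxaaluminol-2-uide (cyclic alkenylaluminate) | [Na+].CC1=CCO[Al-]1(OCCOC)OCCOC | intermediate
15 | (2Z)-3-iodobut-2-en-1-ol | C/C(I)=C/CO | intermediate
16 | diethyl (3-methylbut-2-enyl)phosphonate | CCOP(=O)(CC=C(C)C)OCC | intermediate
17 | 5-bromo-2,3-dihydroxybenzaldehyde | O=Cc1cc(Br)cc(O)c1O | starting material
18 | 5-bromo-2-hydroxy-3-(triisopropylsilyloxy)benzaldehyde | O=Cc1cc(Br)cc(O[Si](C(C)C)(C(C)C)C(C)C)c1O | intermediate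
19 | 5-bromo-2-(tetrahydro-2H-pyran-2-yloxy)-3-(triisopropylsilyloxy)benzaldehyde | O=Cc1cc(Br)cc(O[Si](C(C)C)(C(C)C)C(C)C)c1OC1CCCCO1 | intermediate
20 | 2-[4-bromo-2-ethenyl-6-(triisopropylsilyloxy)phenoxy]tetrahydro-2H-pyran | C=Cc1cc(Br)cc(O[Si](C(C)C)(C(C)C)C(C)C)c1OC1CCCCO1 | intermediate
21 | 9-{2-[5-bromo-2-(tetrahydro-2H-pyran-2-yloxy)-3-(triisopropylsilyloxy)phenyl]ethyl}-9-borabicyclo[3.3.1]nonane | C(Cc1cc(Br)cc(O[Si](C(C)C)(C(C)C)C(C)C)c1OC1CCCCO1)B1C2CCCC1CCC2 | intermediate
22 | (2Z)-5-[5-bromo-2-(tetrahydro-2H-pyran-2-yloxy)-3-(triisopropylsilyloxy)phenyl]-3-methylpent-2-en-1-ol | OC/C=C(/C)CCc1cc(Br)cc(O[Si](C(C)C)(C(C)C)C(C)C)c1OC1CCCCO1 | intermediate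
23 | [(2S,3R)-3-{2-[5-bromo-2-(tetrahydro-2H-pyran-2-yloxy)-3-(triisopropylsilyloxy)phenyl]ethyl}-3-methyloxiran-2-yl]methanol | OC[C@@H]1O[C@]1(C)CCc2cc(Br)cc(O[Si](C(C)C)(C(C)C)C(C)C)c2OC3CCCCO3 | intermediate
24 | [(2S,3R)-3-{2-[5-bromo-2-hydroxy-3-(triisopropylsilyloxy)phenyl]ethyl}-3-methyloxiran-2-yl]methanol | OC[C@@H]1O[C@]1(C)CCc2cc(Br)cc(O[Si](C(C)C)(C(C)C)C(C)C)c2O | intermediate
25 | (1S)-1-[(2S)-6-bromo-2-methyl-8-(triisopropylsilyloxy)-3,4-dihydro-2H-chromen-2-yl]ethane-1,2-diol | OC[C@H](O)[C@]1(C)CCc2cc(Br)cc(O[Si](C(C)C)(C(C)C)C(C)C)c2O1 | intermediate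
26 | (2S)-6-bromo-2-methyl-8-(triisopropylsilyloxy)-3,4-dihydro-2H-chromene-2-carbaldehyde | O=C[C@]1(C)CCc2cc(Br)cc(O[Si](C(C)C)(C(C)C)C(C)C)c2O1 | intermediate
27 | lithium salt of 16 (α-lithiated phosphonate) | [Li+].CCOP(=O)(OCC)[CH-]C=C(C)C | intermediate
28 | (2S)-6-bromo-2-methyl-2-[(1E)-4-methylpenta-1,3-dienyl]-8-(triisopropylsilyloxy)-3,4-dihydro-2H-chromene | CC(C)=C/C=C/[C@]1(C)CCc2cc(Br)cc(O[Si](C(C)C)(C(C)C)C(C)C)c2O1 | intermediate
29 | 6-lithio derivative of 28 (aryllithium) | CC(C)=C/C=C/[C@]1(C)CCc2cc([Li])cc(O[Si](C(C)C)(C(C)C)C(C)C)c2O1 | intermediate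
30 | (2S)-2-methyl-2-[(1E)-4-methylpenta-1,3-dienyl]-8-(triisopropylsilyloxy)-3,4-dihydro-2H-chromene-6-carbaldehyde | CC(C)=C/C=C/[C@]1(C)CCc2cc(C=O)cc(O[Si](C(C)C)(C(C)C)C(C)C)c2O1 | intermediate
31 | silyl aldol adduct: 3-methoxy-6-(3-methylbut-2-enyl)-5-(triethylsilyloxy)-2-[(3S)-3-aryl-3-(triethylsilyloxy)propanoyl]cyclohex-2-en-1-one, aryl = chromanyl group of 30 | CC(C)=C/C=C/[C@]1(C)CCc2cc([C@@H](O[Si](CC)(CC)CC)CC(=O)C3=C(OC)CC(O[Si](CC)(CC)CC)C(CC=C(C)C)C3=O)cc(O[Si](C(C)C)(C(C)C)C(C)C)c2O1 | intermediate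
32 | (2S)-7-hydroxy-6-(3-methylbut-2-enyl)-2-[(2S)-2-methyl-2-[(1E)-4-methylpenta-1,3-dienyl]-8-(triisopropylsilyloxy)-3,4-dihydro-2H-chromen-6-yl]-2,3,7,8-tetrahydro-4H-chromene-4,5(6H)-dione (mixture at C6/C7) | CC(C)=C/C=C/[C@]1(C)CCc2cc([C@@H]3CC(=O)C4=C(CC(O)C(CC=C(C)C)C4=O)O3)cc(O[Si](C(C)C)(C(C)C)C(C)C)c2O1 | intermediate
33 | (2S)-6-(3-methylbut-2-enyl)-2-[chromanyl group of 30]-2,3-dihydro-4H-chromene-4,5,7(6H,8H)-trione | CC(C)=C/C=C/[C@]1(C)CCc2cc([C@@H]3CC(=O)C4=C(CC(=O)C(CC=C(C)C)C4=O)O3)cc(O[Si](C(C)C)(C(C)C)C(C)C)c2O1 | intermediate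
34 | (2S)-5,7-dihydroxy-6-(3-methylbut-2-enyl)-2-[(2S)-2-methyl-2-[(1E)-4-methylpenta-1,3-dienyl]-8-(triisopropylsilyloxy)-3,4-dihydro-2H-chromen-6-yl]-2,3-dihydro-4H-chromen-4-one | CC(C)=C/C=C/[C@]1(C)CCc2cc([C@@H]3CC(=O)c4c(cc(O)c(CC=C(C)C)c4O)O3)cc(O[Si](C(C)C)(C(C)C)C(C)C)c2O1 | intermediate
35 | (2S)-5,7-dihydroxy-2-[(2S)-8-hydroxy-2-methyl-2-[(1E)-4-methylpenta-1,3-dienyl]-3,4-dihydro-2H-chromen-6-yl]-6-(3-methylbut-2-enyl)-2,3-dihydro-4H-chromen-4-one | CC(C)=C/C=C/[C@]1(C)CCc2cc([C@@H]3CC(=O)c4c(cc(O)c(CC=C(C)C)c4O)O3)cc(O)c2O1 | target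

**Step count and risks**

Total step count: 20 (steps 1–6 for the diene, steps 7–17 for the aldehyde including two reagent preparations, steps 18–20 after convergence).
Longest linear sequence: 12 steps (steps 9–17, then 18–20, from 17).

Steps most likely to fail:

1. Step 18. The push–pull diene may add too slowly to the electron-rich aldehyde, so that desilylation of the enol silane wins. Face selection by the catalyst may be incomplete. The non-aromatic pyranone may also open by retro-oxa-Michael reaction and lose configuration at C2. Fallback, setting out from 10 and 30 and returning at 32: the hydroxyl of 10 is silylated (Et3SiCl, imidazole) to 2-acetyl-3-methoxy-6-(3-methylbut-2-enyl)-5-(triethylsilyloxy)cyclohex-2-en-1-one F1. (+)-B-Chlorodiisopinocampheylborane and Et3N convert the methyl ketone into its enol diisopinocampheylborinate F2, which adds to 30 at −78 °C in a reagent-controlled boron aldol reaction. The (+)-reagent is expected to give the (S)-carbinol by analogy with methyl ketone additions; otherwise its antipode is used. Non-oxidative work-up gives the β-hydroxy ketone F3, and PPTS in methanol closes ring C with loss of methanol and of the silyl group to give 32.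

2. Step 4. The dianion may react sluggishly with the hindered allylic bromide, so that on warming β-elimination of the alkoxide and aromatisation to a resorcinol ether, γ-deprotonation or O-alkylation take over. Fallback, setting out from 4 and returning at 7: the dianion of 4 is alkylated at −78 °C with the smaller and faster allyl bromide to give 5-hydroxy-2-iodo-3-methoxy-6-(prop-2-enyl)cyclohex-2-en-1-one F4. Olefin cross-metathesis with 2-methylbut-2-ene (second-generation Grubbs catalyst RuCl2(=CHPh)(H2IMes)(PCy3), CH2Cl2, 40 °C) then turns the allyl group into the prenyl group of 7.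

3. Step 6. Enolisation may take place at the ring γ-carbon instead of the acetyl methyl group, and the labile enol silane (or the vinylogous ester in the acidic work-up of step 5) may hydrolyse during isolation. Fallback, setting out from 7 and 8 and returning at 32: the Stille coupling of step 5 is worked up without acid so that enol ether 9 is isolated. Silylation (Et3SiCl, imidazole) gives 2-(1-ethoxyvinyl)-3-methoxy-6-(3-methylbut-2-enyl)-5-(triethylsilyloxy)cyclohex-2-en-1-one F5, a 1,3-dialkoxy diene whose position is fixed by the cross-coupling and not by an enolisation. F5 is combined with 30 under the titanium–BINOL conditions of step 18 (hetero-Diels–Alder reaction of a dialkoxy diene), and PPTS in wet methanol hydrolyses the adduct to 32.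

Further compounds
F1 | step 18 | 2-acetyl-3-methoxy-6-(3-methylbut-2-enyl)-5-(triethylsilyloxy)cyclohex-2-en-1-one | CC(=O)C1=C(OC)CC(O[Si](CC)(CC)CC)C(CC=C(C)C)C1=O
F2 | step 18 | enol diisopinocampheylborinate of F1 | C=C(OB([C@H]1C[C@H]2C[C@@H]([C@@H]1C)C2(C)C)[C@H]1C[C@H]2C[C@@H]([C@@H]1C)C2(C)C)C1=C(OC)CC(O[Si](CC)(CC)CC)C(CC=C(C)C)C1=O
F3 | step 18 | 2-[(3S)-3-hydroxy-3-aryl-propanoyl]-3-methoxy-6-(3-methylbut-2-enyl)-5-(triethylsilyloxy)cyclohex-2-en-1-one, aryl = chromanyl group of 30 | CC(C)=C/C=C/[C@]1(C)CCc2cc([C@@H](O)CC(=O)C3=C(OC)CC(O[Si](CC)(CC)CC)C(CC=C(C)C)C3=O)cc(O[Si](C(C)C)(C(C)C)C(C)C)c2O1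
F4 | step 4 | 5-hydroxy-2-iodo-3-methoxy-6-(prop-2-enyl)cyclohex-2-en-1-one | COC1=C(I)C(=O)C(CC=C)C(O)C1
F5 | step 6 | 2-(1-ethoxyvinyl)-3-methoxy-6-(3-methylbut-2-enyl)-5-(triethylsilyloxy)cyclohex-2-en-1-one | CCOC(=C)C1=C(OC)CC(O[Si](CC)(CC)CC)C(CC=C(C)C)C1=O
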